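## Retrosynthetic overview

- **Feature:** the 2,5-dihydrofuran ring O–C5–C6=C7–C8 holds one alkene, the trisubstituted C6=C7 bond (C6 shared with the cyclohexane). It lies between the two sp3 ether carbons C5 and C8, so both centres can be fixed first and the ring closed last at the alkene.
- **C11=C12:** Wittig union of the furanoid C15 phosphonium salt with the C25 aldehyde apo-12'-lycopenal, itself made from pseudoionone + C2 (ψ-C15 salt) and one end of the C10 dialdehyde.
- **C6=C7:** ring-closing metathesis of the C5-tertiary / C8-secondary bis-allylic ether (C6 methylidene + C8 vinyl, loss of ethene).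
- **C8–O:** iridium-catalysed branched allylic etherification of the copper alkoxide of the (3S,5R)-methylidene carbinol with a prenol-derived dienyl phosphate, which sets C8. The carbinol comes from ketoisophorone via actinol (C3), cyclogeraniol, Sharpless epoxide (C5), iodide and zinc.
- **Ring order:** the cyclohexane is carried in from ketoisophorone. The dihydrofuran is the only ring that is built.

Key step: step 16

Remark (numbering): carotenoid numbering is used for the end group: C1 = CMe2, C3 = CH–O, C5 = C(CH3)–O, C6, C7, C8, C9(CH3)=C10, C11.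

Remark (assumption): the (Sa,Sc,Sc) enantiomer of the BINOL/bis(1-phenylethyl)amine phosphoramidite is taken to give the (8S) ether, by analogy with (S)-branched ethers from cinnamyl-type electrophiles. If a trial with CuOt-Bu shows the opposite sense, the mirror-image ligand is used and nothing else changes.

## Route

### Ring fragment (steps 1–9)

Step 1
Reactants: 1 ketoisophorone (2,6,6-trimethylcyclohex-2-ene-1,4-dione)
Product: 2 (6R)-levodione [(6R)-2,2,6-trimethylcyclohexane-1,4-dione]
Conditions: OYE2 ene-reductase, NADP+ (cat), glucose dehydrogenase, D-glucose, KPi buffer pH 7, 30 °C; prompt extraction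
Reagents that add atoms: none
Why: Enzymatic asymmetric conjugate reduction (old-yellow-enzyme type), well established for this enedione, in which net anti addition of H2 across C2=C3 inside the chiral active site should set the methyl-bearing carbon as (R).

Step 2
Reactants: 2 (6R)-levodione
Product: 3 (4R,6R)-actinol [(4R,6R)-4-hydroxy-2,2,6-trimethylcyclohexanone; OH trans to the 6-methyl]
Conditions: L-Selectride (1.05 equiv), THF, −78 °C; then NaOH, H2O2, 0 °C
Reagents that add atoms: none
Why: Sterically governed hydride reduction in which the bulky borohydride takes only the C4 carbonyl (C1 is flanked by CMe2 and CHMe) and, as with 3,3,5-trimethylcyclohexanone, attacks equatorially because the axial C2 methyl blocks the axial path, so the axial (4R)-alcohol trans to the equatorial C6 methyl is expected by substrate control.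

Step 3
Reactants: 3 (4R,6R)-actinol
Product: 4 (4R,6R)-4-(tert-butyldimethylsilyloxy)-2,2,6-trimethylcyclohexanone
Conditions: TBSCl, imidazole, DMF, rt
Reagents that add atoms: tert-butyldimethylsilyl chloride CC(C)(C)[Si](C)(C)Cl
Why: Imidazole-promoted silylation of a secondary alcohol, which touches no stereocentre.

Step 4
Reactants: 4 silyloxy ketone
Product: 6 (3R)-enol triflate [(4R)-4-TBSO-2,6,6-trimethylcyclohex-1-en-1-yl trifluoromethanesulfonate], via lithium enolate 5 (not isolated)
Conditions: LDA (1.2 equiv), THF, −78 → 0 °C; PhNTf2, −78 °C → rt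
Reagents that add atoms: N-phenylbis(trifluoromethanesulfonimide) O=S(=O)(N(c1ccccc1)S(=O)(=O)C(F)(F)F)C(F)(F)F
Why: Enolate O-triflation in which the ketone has a single α-hydrogen, so only the tetrasubstituted C5=C6 enolate can form, the methyl stereocentre is erased on purpose, and the γ-silyloxy group cannot β-eliminate.

Step 5
Reactants: 6 enol triflate
Product: 7 methyl (4R)-4-TBSO-2,6,6-trimethylcyclohex-1-ene-1-carboxylate
Conditions: CO (1 atm), Pd(OAc)2 (5 mol %), dppp, Et3N, MeOH/DMF, 60 °C
Reagents that add atoms: carbon monoxide [C-]#[O+]; methanol CO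
Why: Palladium-catalysed alkoxycarbonylation of an enol triflate (oxidative addition, CO insertion, methanolysis), a reaction known for 2,6,6-trimethylcyclohexenyl triflates.

Step 6
Reactants: 7 methyl ester
Product: 8 (3R)-3-TBSO-β-cyclogeraniol {[(4R)-4-TBSO-2,6,6-trimethylcyclohex-1-en-1-yl]methanol}
Conditions: DIBAL-H (2.5 equiv), CH2Cl2, −78 → 0 °C; Rochelle salt
Reagents that add atoms: none
Why: DIBAL-H 1,2-reduction of an α,β-unsaturated ester to the allylic alcohol, to which the silyl ether is inert.

Step 7
Reactants: 8 silyloxy cyclogeraniol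
Product: 9 (3S,5R,6R)-5,6-epoxy-3-TBSO-cyclogeraniol (epoxide on the ring face anti to the C3 silyloxy group)
Conditions: Ti(OiPr)4 (20 mol %), D-(−)-DET (24 mol %), t-BuOOH (decane), 4 Å MS, CH2Cl2, −20 °C
Reagents that add atoms: tert-butyl hydroperoxide CC(C)(C)OO
Why: Sharpless asymmetric epoxidation of a tetrasubstituted allylic alcohol, in which the D-(−)-tartrate complex delivers oxygen to the face anti to C3–OTBS and so sets C5 (and the transient C6) by reagent control over the weak substrate bias.

Step 8
Reactants: 9 epoxy alcohol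
Product: 10 epoxy iodide (7-iodide of 9 with unchanged spatial arrangement at C3, C5 and C6; the C6 descriptor becomes S by priority only)
Conditions: I2, PPh3, imidazole, THF/MeCN, 0 °C → rt, dark
Reagents that add atoms: iodine II
Why: Appel-type iodination (Garegg–Samuelsson conditions) by SN2 at the primary carbon, where the oxirane ties back two of the three β-substituents so that displacement is easier than at a true neopentyl centre, and imidazole buffering spares the epoxide.

Step 9
Reactants: 10 epoxy iodide
Product: 11 (3S,5R)-methylidene carbinol [(1R,5S)-5-TBSO-1,3,3-trimethyl-2-methylidenecyclohexan-1-ol]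
Conditions: Zn dust (activated), EtOH, reflux
Reagents that add atoms: none
Why: Reductive fragmentation of a 2,3-epoxy iodide (zinc insertion, then β-elimination with C6–O cleavage) gives the 1,3-transposed allylic alcohol, and because the C5–O bond is never broken the C5 configuration is retained.

### Side-chain electrophile (steps 10–14)

Step 10
Reactants: 12 prenol (3-methylbut-2-en-1-ol)
Product: 13 prenyl TBS ether
Conditions: TBSCl, imidazole, CH2Cl2, 0 °C → rt
Reagents that add atoms: tert-butyldimethylsilyl chloride CC(C)(C)[Si](C)(C)Cl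
Why: Standard silylation of a primary alcohol, chosen so that C11–O and C3–O can later be freed together by fluoride.

Step 11
Reactants: 13 prenyl TBS ether
Product: 15 (E)-4-TBSO-2-methylbut-2-enal, via allylic alcohol 14 (not isolated)
Conditions: SeO2 (0.3 equiv), t-BuOOH, CH2Cl2, 0 °C → rt; crude product: MnO2, CH2Cl2, rt
Reagents that add atoms: selenium dioxide O=[Se]=O; tert-butyl hydroperoxide CC(C)(C)OO
Why: Selenium dioxide allylic oxidation (ene reaction then [2,3]-sigmatropic shift) is inherently selective for the (E)-methyl group of a trisubstituted alkene, and MnO2 converges the alcohol/aldehyde mixture on the enal.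

Step 12
Reactants: 15 enal
Product: 16 ethyl (2E,4E)-6-TBSO-4-methylhexa-2,4-dienoate
Conditions: (EtO)2P(O)CH2CO2Et, NaH, THF, 0 °C → rt
Reagents that add atoms: triethyl phosphonoacetate CCOC(=O)CP(=O)(OCC)OCC
Why: Horner–Wadsworth–Emmons olefination with a stabilised phosphonate, which is E-selective and leaves the existing C9=C10 geometry alone.

Step 13
Reactants: 16 dienoate
Product: 17 (2E,4E)-6-TBSO-4-methylhexa-2,4-dien-1-ol
Conditions: DIBAL-H (2.2 equiv), CH2Cl2, −78 °C; Rochelle salt
Reagents that add atoms: none
Why: DIBAL-H 1,2-reduction of a dienoate to the dienol without conjugate reduction.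

Step 14
Reactants: 17 dienol
Product: 18 diethyl (2E,4E)-6-TBSO-4-methylhexa-2,4-dienyl phosphate
Conditions: (EtO)2P(O)Cl, pyridine, DMAP (cat), CH2Cl2, 0 °C; short Et3N-deactivated silica plug, used at once
Reagents that add atoms: diethyl chlorophosphate CCOP(=O)(Cl)OCC
Why: O-Phosphorylation of a primary allylic alcohol gives a leaving group that ionises readily on iridium but releases no nucleophilic alkoxide.

### Coupling, key step and C15 salt (steps 15–19)

Step 15
Reactants: 11 methylidene carbinol; 18 dienyl phosphate
Product: 21 (3S,5R,8S)-bis-allylic ether (C5 tertiary ether of 11 with the 8S carbinol carbon bearing vinyl and the (E)-C(CH3)=CH–CH2OTBS group), via lithium alkoxide 19 (not isolated), via copper(I) alkoxide 20 (not isolated)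
Conditions: 11, n-BuLi, THF, −78 → 0 °C; CuI, 0 °C → rt; then 18 (1.5 equiv), [Ir(cod)Cl]2 (4 mol %), (Sa,Sc,Sc)-phosphoramidite (8 mol %, pre-activated with n-PrNH2), THF, rt; Et3N-deactivated silica
Reagents that add atoms: none
Why: Iridium-catalysed asymmetric allylic etherification with a copper(I) alkoxide, in which the cyclometallated Ir–phosphoramidite ionises the linear phosphate to an η3-allyl complex and the soft tertiary alkoxide attacks the substituted terminus anti to the metal, so that the branched ether forms, C8 is set by the ligand (catalyst control), and no small alkoxide from the leaving group can outrun the hindered nucleophile.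

Step 16
Reactants: 21 bis-allylic ether
Product: 22 (3S,5R,8S)-3,11-bis-O-TBS furanoid C15 diol [(2S,6S,7aR)-6-TBSO-2-[(E)-4-TBSO-but-2-en-2-yl]-4,4,7a-trimethyl-2,4,5,6,7,7a-hexahydrobenzofuran]
Conditions: Hoveyda–Grubbs-type catalyst with the N,N'-di(o-tolyl) NHC (10 mol % in portions), 1,4-benzoquinone (20 mol %), toluene (0.002 M), 80–100 °C, Ar sparge; Et3N-deactivated silica
Reagents that add atoms: none
Why: Ring-closing olefin metathesis: ruthenium initiates at the only monosubstituted alkene, the C8 vinyl group, to give the C7 alkylidene, which adds [2+2] across the C6 methylidene with C7 bonding to C6 and Ru to the CH2 terminus, and cycloreversion releases Ru=CH2, which carries the chain and leaves as ethene. The closest known reaction type is the closure of allyl ethers of 2-methylidene carbinols to 2,5-dihydrofurans, including ethers made by metal-catalysed branched allylic etherification. The one ring formed (O–C5–C6=C7–C8) closes in a 5-exo sense at the inner carbon of the methylidene, so the new trisubstituted alkene is endocyclic to the furan ring and exocyclic to the cyclohexane. No stereocentre is formed or touched, since C5 and C8 stay sp3 ether carbons and carry over the configurations set in steps 7 and 15. The step needs site selectivity (the trisubstituted C9=C10 bond stays out, since closure onto it would give only a strained small ring) and cyclisation ahead of vinyl dimerisation or Ru–H isomerisation; this is secured by the favoured chair with C5–O axial and C3–OTBS and C5–CH3 equatorial, which holds the alkylidene over the face of C6=CH2, by the quaternary C5 (Thorpe–Ingold effect), and by high dilution, ethene removal and benzoquinone. The crowding of a methylidene flanked by the quaternary C1 and C5 is met with the small o-tolyl NHC ligand and heat.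

Step 17
Reactants: 22 bis-silyl ether
Product: 23 (3S,5R,8S)-furanoid C15 diol
Conditions: TBAF (3 equiv), THF, 0 °C → rt; Et3N-deactivated silica
Reagents that add atoms: none
Why: Fluoride-mediated desilylation frees both hydroxyls in one basic, non-oxidative operation, which avoids acid (C8 epimerisation) and hydride-abstracting oxidants such as DDQ (the C8–H is a doubly allylic ether C–H).

Step 18
Reactants: 23 diol
Product: 24 (3S,5R,8S)-furanoid C15 allylic bromide (C11–Br, free C3–OH)
Conditions: NBS, Me2S, CH2Cl2, 0 °C (reagent formation); 23, −20 → 0 °C; cold aqueous work-up, used at once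
Reagents that add atoms: N-bromosuccinimide O=C1CCC(=O)N1Br
Why: Corey–Kim-type halogenation under neutral conditions, in which only the allylic alkoxysulfonium ion is displaced by bromide (SN2) while the one at the saturated C3 alcohol reverts to the alcohol on work-up.

Step 19
Reactants: 24 allylic bromide
Product: 25 (3S,5R,8S)-furanoid C15 triphenylphosphonium bromide (free C3–OH)
Conditions: PPh3, EtOAc, rt, dark; salt collected by filtration
Reagents that add atoms: triphenylphosphine c1ccc(cc1)P(c1ccccc1)c1ccccc1
Why: SN2 quaternisation of triphenylphosphine by a primary allylic bromide in a neutral medium, with purification by precipitation.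

### C25 aldehyde (steps 20–22)

Step 20
Reactants: 26 (3E,5E)-pseudoionone
Product: 27 vinyl-ψ-ionol [(4E,6E)-3,7,11-trimethyldodeca-1,4,6,10-tetraen-3-ol, racemic at C3]
Conditions: CH2=CHMgBr, THF, −20 → 0 °C; then H2O
Reagents that add atoms: vinylmagnesium bromide C=C[Mg]Br
Why: Grignard 1,2-addition to a dienone, where the new carbinol centre is racemic and is lost in the next step.

Step 21
Reactants: 27 vinyl-ψ-ionol
Product: 28 [(2E,4E,6E)-3,7,11-trimethyldodeca-2,4,6,10-tetraenyl]triphenylphosphonium bromide
Conditions: PPh3·HBr, MeOH, 0 °C → rt; crystallisation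
Reagents that add atoms: triphenylphosphine hydrobromide [Br-].[PH+](c1ccccc1)(c1ccccc1)c1ccccc1
Why: Allylic transposition with phosphonium salt formation, in which the tertiary bis-allylic alcohol ionises and PPh3 captures the delocalised cation at its primary terminus, as practised for the lycopene C15 salt, with the (E)-salt enriched by crystallisation.

Step 22
Reactants: 28 ψ-C15 phosphonium bromide; 29 (2E,4E,6E)-2,7-dimethylocta-2,4,6-trienedial (C10 dialdehyde)
Product: 31 all-E apo-12'-lycopenal (C25 aldehyde), via ylide 30 (not isolated)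
Conditions: 29 (3 equiv), NaOMe, MeOH/CH2Cl2, 0 °C → rt, slow addition of 28; then EtOH, reflux; crystallisation, excess 29 recovered
Reagents that add atoms: none
Why: Wittig olefination with a semi-stabilised allylic ylide, in which excess of the symmetrical dialdehyde secures monocondensation and the Z isomer at the new disubstituted bond is isomerised thermally to E.

### Final coupling (step 23)

Step 23
Reactants: 25 furanoid C15 phosphonium bromide; 31 C25 aldehyde
Product: 33 target (3S,5R,8S,all-E)-5,8-epoxy-5,8-dihydro-β,ψ-caroten-3-ol, via ylide 32 (not isolated)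
Conditions: 25 + 31, CH2Cl2/MeOH, NaOMe added last, 0 °C → rt; then EtOH, reflux, Ar, dark; crystallisation
Reagents that add atoms: none
Why: Wittig olefination in which the allylic ylide is generated in the presence of the aldehyde and trapped before the ring oxygen at C8 can leave by vinylogous β-elimination, the free C3 hydroxyl is tolerated as in hydroxy-carotenoid practice, no stereocentre is touched, and the hindered 11Z isomer is converted thermally into the all-E polyene.

## Compound list

1 | ketoisophorone | CC1=CC(=O)CC(C)(C)C1=O | starting material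
2 | (6R)-levodione | O=C1C(C)(C)CC(=O)C[C@H]1C | intermediate
3 | (4R,6R)-actinol | O=C1C(C)(C)C[C@H](O)C[C@H]1C | intermediate
4 | (4R,6R)-4-TBSO-2,2,6-trimethylcyclohexanone | O=C1C(C)(C)C[C@H](O[Si](C)(C)C(C)(C)C)C[C@H]1C | intermediate
5 | lithium enolate of 4 | CC1=C(O[Li])C(C)(C)C[C@H](O[Si](C)(C)C(C)(C)C)C1 | intermediate
6 | (3R)-enol triflate | CC1=C(OS(=O)(=O)C(F)(F)F)C(C)(C)C[C@H](O[Si](C)(C)C(C)(C)C)C1 | intermediate
7 | methyl (4R)-4-TBSO-2,6,6-trimethylcyclohex-1-ene-1-carboxylate | CC1=C(C(=O)OC)C(C)(C)C[C@H](O[Si](C)(C)C(C)(C)C)C1 | intermediate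
8 | (3R)-3-TBSO-β-cyclogeraniol | CC1=C(CO)C(C)(C)C[C@H](O[Si](C)(C)C(C)(C)C)C1 | intermediate
9 | (3S,5R,6R)-5,6-epoxy-3-TBSO-cyclogeraniol | C[C@]12O[C@@]1(CO)C(C)(C)C[C@H](O[Si](C)(C)C(C)(C)C)C2 | intermediate
10 | epoxy iodide | C[C@]12O[C@@]1(CI)C(C)(C)C[C@H](O[Si](C)(C)C(C)(C)C)C2 | intermediate
11 | (3S,5R)-methylidene carbinol | C=C1C(C)(C)C[C@H](O[Si](C)(C)C(C)(C)C)C[C@@]1(C)O | intermediate
12 | prenol | CC(C)=CCO | starting material
13 | prenyl TBS ether | CC(C)=CCO[Si](C)(C)C(C)(C)C | intermediate
14 | (E)-4-TBSO-2-methylbut-2-en-1-ol | OC/C(C)=C/CO[Si](C)(C)C(C)(C)C | intermediate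
15 | (E)-4-TBSO-2-methylbut-2-enal | O=C/C(C)=C/CO[Si](C)(C)C(C)(C)C | intermediate
16 | ethyl (2E,4E)-6-TBSO-4-methylhexa-2,4-dienoate | CCOC(=O)/C=C/C(C)=C/CO[Si](C)(C)C(C)(C)C | intermediate
17 | (2E,4E)-6-TBSO-4-methylhexa-2,4-dien-1-ol | OC/C=C/C(C)=C/CO[Si](C)(C)C(C)(C)C | intermediate
18 | diethyl dienyl phosphate | CCOP(=O)(OCC)OC/C=C/C(C)=C/CO[Si](C)(C)C(C)(C)C | intermediate
19 | lithium alkoxide of 11 | C=C1C(C)(C)C[C@H](O[Si](C)(C)C(C)(C)C)C[C@@]1(C)O[Li] | intermediate
20 | copper(I) alkoxide of 11 | C=C1C(C)(C)C[C@H](O[Si](C)(C)C(C)(C)C)C[C@@]1(C)O[Cu] | intermediate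
21 | (3S,5R,8S)-bis-allylic ether (metathesis precursor) | C=C1C(C)(C)C[C@H](O[Si](C)(C)C(C)(C)C)C[C@@]1(C)O[C@@H](C=C)/C(C)=C/CO[Si](C)(C)C(C)(C)C | intermediate
22 | (3S,5R,8S)-3,11-bis-O-TBS furanoid C15 diol (metathesis product) | CC(C)(C)[Si](C)(C)OC/C=C(C)/[C@@H]1C=C2C(C)(C)C[C@H](O[Si](C)(C)C(C)(C)C)C[C@@]2(C)O1 | intermediate
23 | (3S,5R,8S)-furanoid C15 diol | OC/C=C(C)/[C@@H]1C=C2C(C)(C)C[C@H](O)C[C@@]2(C)O1 | intermediate
24 | furanoid C15 allylic bromide | BrC/C=C(C)/[C@@H]1C=C2C(C)(C)C[C@H](O)C[C@@]2(C)O1 | intermediate
25 | furanoid C15 triphenylphosphonium bromide | c1ccccc1[P+](c1ccccc1)(c1ccccc1)C/C=C(C)/[C@@H]1C=C2C(C)(C)C[C@H](O)C[C@@]2(C)O1.[Br-] | intermediate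
26 | (3E,5E)-pseudoionone | CC(C)=CCC/C(C)=C/C=C/C(C)=O | starting material
27 | vinyl-ψ-ionol (racemic) | CC(C)=CCC/C(C)=C/C=C/C(C)(O)C=C | intermediate
28 | ψ-C15 triphenylphosphonium bromide | CC(C)=CCC/C(C)=C/C=C/C(C)=C/C[P+](c1ccccc1)(c1ccccc1)c1ccccc1.[Br-] | intermediate
29 | C10 dialdehyde | O=C/C(C)=C/C=C/C=C(C)/C=O | starting material
30 | ylide from 28 | CC(C)=CCC/C(C)=C/C=C/C(C)=C/C=P(c1ccccc1)(c1ccccc1)c1ccccc1 | intermediate
31 | apo-12'-lycopenal (C25 aldehyde) | CC(C)=CCC/C(C)=C/C=C/C(C)=C/C=C/C(C)=C/C=C/C=C(C)/C=O | intermediate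
32 | ylide from 25 | c1ccccc1P(c1ccccc1)(c1ccccc1)=C/C=C(C)/[C@@H]1C=C2C(C)(C)C[C@H](O)C[C@@]2(C)O1 | intermediate
33 | target, CNP0182031.1 | CC(C)=CCC/C(C)=C/C=C/C(C)=C/C=C/C(C)=C/C=C/C=C(C)/C=C/C=C(\C)[C@@H]1C=C2C(C)(C)C[C@H](O)C[C@@]2(C)O1 | target

## Step count and risks

Total step count: 23.
Longest linear sequence: 15 (steps 1–9, 15–19, 23).

**Step 16 (ring-closing metathesis).** The C7 alkylidene may fail to engage a methylidene crowded by two quaternary neighbours. Dimerisation through the vinyl group, catalyst decay and Ru–H migration of the vinyl double bond would then take over.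

The fallback gives up the metathesis and the control of C8. It sets out from 9 and comes back at 23.
- 9 is oxidised (SO3·pyridine, DMSO, Et3N) to the epoxy aldehyde F1.
- F1 is extended by Horner–Wadsworth–Emmons reaction with triethyl 3-methyl-4-phosphonocrotonate and LiHMDS to the (7E,9E)-5,6-epoxy C15 ester F2.
- F2 is reduced with DIBAL-H to the 5,6-epoxy C15 alcohol F3.
- A trace of acid (cat TsOH, CH2Cl2, 0 °C) triggers the classical 5,6-epoxide to 5,8-furanoid rearrangement, with C5 retained.
- The rearrangement gives the (8S)-furanoid 3-O-TBS alcohol F4 together with its (8R)-epimer F5. They are separated by chromatography, and F5 is re-equilibrated with acid.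
- TBAF on F4 gives 23.

**Step 15 (iridium-catalysed etherification).** Capture of the allyl-iridium intermediate by the hindered tertiary alkoxide may be slow. That would bring erosion of branched selectivity, elimination to a triene, or weak catalyst control at C8.

The fallback takes C8 from a preformed stereocentre instead of the catalyst. It sets out from 15 and 11 and comes back at 21.
- Vinylmagnesium bromide adds to 15 to give the racemic bis-allylic carbinol F6.
- Lipase resolution (CAL-B, vinyl acetate) follows the usual size rule: it leaves the (S)-alcohol F7 and acylates the antipode to the (R)-acetate F8.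
- Methyl chloroformate/pyridine converts F7 into the (S)-methyl carbonate F9.
- Rhodium-catalysed enantiospecific allylic etherification (RhCl(PPh3)3, P(OMe)3, THF) with the copper alkoxide 20 gives 21. The alkoxide is made from 11, used in excess and recovered. The reaction substitutes at the carbon that bore the leaving group with net retention.

**Step 8 (iodination).** Displacement at a primary carbon next to a fully substituted centre may be slow. Opening or deoxygenation of the oxirane by the phosphine–iodine reagent could then compete.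

The fallback replaces SN2 by electron transfer. It sets out from 9 and comes back at 11.
- 9 is mesylated on oxygen (MsCl, Et3N, CH2Cl2, 0 °C) to the epoxy mesylate F10.
- Sodium naphthalenide (THF, −78 °C) cleaves the C7–O bond reductively and opens the epoxide by β-elimination. This gives 11 directly and skips step 9.

## Further compounds

F1 | step 16 | (3S,5R,6S)-5,6-epoxy-3-TBSO-cyclocitral (epoxy aldehyde) | C[C@]12O[C@@]1(C=O)C(C)(C)C[C@H](O[Si](C)(C)C(C)(C)C)C2
F2 | step 16 | ethyl (7E,9E)-5,6-epoxy-3-TBSO C15 dienoate | C[C@]12O[C@@]1(/C=C/C(C)=C/C(=O)OCC)C(C)(C)C[C@H](O[Si](C)(C)C(C)(C)C)C2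
F3 | step 16 | (7E,9E)-5,6-epoxy-3-TBSO C15 alcohol | C[C@]12O[C@@]1(/C=C/C(C)=C/CO)C(C)(C)C[C@H](O[Si](C)(C)C(C)(C)C)C2
F4 | step 16 | (3S,5R,8S)-3-O-TBS furanoid C15 alcohol | OC/C=C(C)/[C@@H]1C=C2C(C)(C)C[C@H](O[Si](C)(C)C(C)(C)C)C[C@@]2(C)O1
F5 | step 16 | (3S,5R,8R)-3-O-TBS furanoid C15 alcohol | OC/C=C(C)/[C@H]1C=C2C(C)(C)C[C@H](O[Si](C)(C)C(C)(C)C)C[C@@]2(C)O1
F6 | step 15 | racemic (E)-6-TBSO-4-methylhexa-1,4-dien-3-ol | C=CC(O)/C(C)=C/CO[Si](C)(C)C(C)(C)C
F7 | step 15 | (S,E)-6-TBSO-4-methylhexa-1,4-dien-3-ol | O[C@@H](C=C)/C(C)=C/CO[Si](C)(C)C(C)(C)C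
F8 | step 15 | (R,E)-6-TBSO-4-methylhexa-1,4-dien-3-yl acetate | CC(=O)O[C@H](C=C)/C(C)=C/CO[Si](C)(C)C(C)(C)C
F9 | step 15 | (S,E)-6-TBSO-4-methylhexa-1,4-dien-3-yl methyl carbonate | COC(=O)O[C@@H](C=C)/C(C)=C/CO[Si](C)(C)C(C)(C)C
F10 | step 8 | epoxy mesylate of 9 | C[C@]12O[C@@]1(COS(C)(=O)=O)C(C)(C)C[C@H](O[Si](C)(C)C(C)(C)C)C2
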